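**Retrosynthetic overview**

1. The chalcone C=C is cut by a Claisen–Schmidt disconnection into 4-hydroxybenzaldehyde (ring B) and a 6-acetyl-5,8-dihydroxy-2H-chromene. Both partners travel as MOM ethers, because a free hydroquinone and a free 4-hydroxybenzaldehyde behave poorly in alkali.
2. The 5,8-hydroquinone comes from a 5,8-dimethoxyarene (oxidative demethylation, then reduction) and the C3=C4 alkene from the chroman (DDQ). The acetyl group comes from C6–H (bromination para to O1, lithiation, Weinreb acylation) and the carbinol C4' from a methyl ketone (MeMgBr).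
3. Feature that carries the plan: C2 of the pyran ring is a fully substituted ether carbon bound to O1, C3, a methyl group and the CH2 C1', and the chain C1'–C2'–C3' ends at the oxygen-bearing C4'. This pattern is what remains when a phenol adds to a CH2=C(CH3)– unit and the resulting CH2–Pd is coupled to methyl vinyl ketone.
4. Key disconnection: O1–C2 and C1'–C2' are made together by an enantioselective domino Wacker–Heck reaction of 3,6-dimethoxy-2-(3-methylbut-3-enyl)phenol. That phenol is made from 2,5-dimethoxyphenol by directed ortho-metalation and copper-catalysed alkylation.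
5. Ring order: aromatic ring A is bought, the pyran ring is the only ring closed (key step), and ring B arrives intact with the aldehyde.

Key step: step 4

Assumption: the (R,R) enantiomer of the ligand is taken to give the C2 configuration drawn. The sense of induction is to be checked on the first batch of 10, and the (S,S) ligand is used instead if it proves opposite.

Remark on numbering: chroman numbering is used throughout (O1, C2, C3, C4, C4a, C5–C8, C8a; side chain C1'–C4').

Remark on descriptors: the target is (2S). The C2 descriptor is R in 9 and 10 and S from 11 onwards only because the CIP ranks of C1' and C3 swap. No bond at C2 is touched after step 4.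

Remark on the ligand: (R,R)-Bn-BOXAX is (Ra)-2,2'-bis[(4R)-4-benzyl-4,5-dihydrooxazol-2-yl]-1,1'-binaphthyl. It is a known, recoverable catalyst component and is not counted in the steps.

Remark on handling: from step 9 on, all chromenes are kept from light and from unnecessary heat.

**Route**

Step 1
Reactants: 1 2,5-dimethoxyphenol
Product: 2 1,4-dimethoxy-2-(methoxymethoxy)benzene
Conditions: MOMCl, K2CO3, acetone, rt
Reagents that add atoms: chloromethyl methyl ether (MOMCl), COCCl
Why: Williamson-type O-alkylation of the phenoxide gives the formaldehyde acetal, which masks the acidic O–H and is the stronger of the two directing groups needed for the ortho-metalation of step 2.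

Step 2
Reactants: 2 1,4-dimethoxy-2-(methoxymethoxy)benzene; 3 4-bromo-2-methylbut-1-ene
Product: 6 1,4-dimethoxy-2-(methoxymethoxy)-3-(3-methylbut-3-en-1-yl)benzene, via the aryllithium 4 (not isolated), via the arylmagnesium bromide 5 (not isolated)
Conditions: n-BuLi, THF, 0 °C to rt; MgBr2·OEt2, 0 °C; Li2CuCl4 (5 mol %), 3, 0 °C to rt
Reagents that add atoms: none
Why: Directed ortho-metalation takes the ring proton lying between OMOM and OMe (cooperative 1,3-direction, the former C6 of 1), and after Li-to-Mg exchange a Kochi-type copper-catalysed sp2–sp3 cross-coupling through a transient arylcuprate displaces the primary bromide by SN2, whereas the far more basic aryllithium would partly eliminate HBr from the homoallylic bromide.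

Step 3
Reactants: 6 1,4-dimethoxy-2-(methoxymethoxy)-3-(3-methylbut-3-en-1-yl)benzene
Product: 7 3,6-dimethoxy-2-(3-methylbut-3-en-1-yl)phenol
Conditions: HCl (ca. 0.3 M in MeOH), rt to 40 °C, stopped at full conversion
Reagents that add atoms: none
Why: Acid-catalysed transacetalisation to methanol cleaves the aryl formaldehyde acetal before the 1,1-disubstituted alkene is protonated at this acidity, as in the usual release of ortho-prenylphenols from their MOM ethers, so cyclisation to the achiral 2,2-dimethylchroman is avoided.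

Step 4
Reactants: 7 3,6-dimethoxy-2-(3-methylbut-3-en-1-yl)phenol; 8 methyl vinyl ketone
Product: 10 (E)-5-[(2R)-5,8-dimethoxy-2-methylchroman-2-yl]pent-3-en-2-one, via the primary alkylpalladium trifluoroacetate 9 (not isolated)
Conditions: Pd(O2CCF3)2 (10 mol %), (R,R)-Bn-BOXAX (40 mol %), p-benzoquinone (4 equiv), 8 (5 equiv), CH2Cl2, rt, 3–4 d
Reagents that add atoms: none
Why: Divalent palladium held by the C2-symmetric bis(oxazoline) binds the 1,1-disubstituted alkene of 7 and the phenol oxygen attacks its internal carbon, which closes the pyran ring by a 6-exo-trig oxypalladation (O1–C2) and leaves the primary alkylpalladium 9. Since the carbon next to palladium in 9 is the fully substituted C2, beta-hydride elimination is shut off, so 9 persists until it inserts the electron-poor alkene of 8 at its terminal carbon (C1'–C2'), and syn beta-hydride elimination then releases the E-enone 10. p-Benzoquinone takes the zerovalent palladium back to divalent palladium. The closest known reaction type is the enantioselective domino Wacker–Heck cyclisation of ortho-(3-methylbut-3-enyl)phenols with acrylates and vinyl ketones under this same catalyst system. C2 is the only new stereocentre and is set by the ligand, which distinguishes the two faces of the coordinated alkene; the (R,R) ligand is chosen so that 10 has the spatial arrangement of the target. The step needs exo rather than 7-endo attack (secured by the Markovnikov bias of the methyl-bearing alkene carbon and the six-membered transition state) and capture by 8 ahead of catalyst decay (secured by the missing beta-hydrogen and the excess of 8), while the two methyl ethers keep ring A from being oxidised to a quinone.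

Step 5
Reactants: 10 (E)-5-[(2R)-5,8-dimethoxy-2-methylchroman-2-yl]pent-3-en-2-one
Product: 11 5-[(2S)-5,8-dimethoxy-2-methylchroman-2-yl]pentan-2-one
Conditions: H2 (1 atm), Pd/C, EtOAc, rt
Reagents that add atoms: none
Why: Heterogeneous catalytic hydrogenation saturates the conjugated C2'=C3' alkene much faster than the ketone or the arene, and no bond at C2 is touched.

Step 6
Reactants: 11 5-[(2S)-5,8-dimethoxy-2-methylchroman-2-yl]pentan-2-one
Product: 12 5-[(2S)-5,8-dimethoxy-2-methylchroman-2-yl]-2-methylpentan-2-ol
Conditions: MeMgBr, THF, −20 to 0 °C; aq NH4Cl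
Reagents that add atoms: methylmagnesium bromide, C[Mg]Br
Why: Grignard 1,2-addition to the unhindered methyl ketone supplies the second methyl group of the C4' dimethylcarbinol.

Step 7
Reactants: 12 5-[(2S)-5,8-dimethoxy-2-methylchroman-2-yl]-2-methylpentan-2-ol
Product: 13 5-[(2S)-6-bromo-5,8-dimethoxy-2-methylchroman-2-yl]-2-methylpentan-2-ol
Conditions: NBS (1.05 equiv), MeCN, 0 °C, dark
Reagents that add atoms: N-bromosuccinimide, O=C1CCC(=O)N1Br
Why: Electrophilic aromatic bromination goes to C6, which is para to the ring oxygen O1 and ortho to the 5-methoxy group, whereas C7 has only one activating oxygen (ortho 8-OMe); this is the orientation seen with 1,2,4-trialkoxybenzenes, and polar, dark conditions suppress radical attack at benzylic C4.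

Step 8
Reactants: 13 5-[(2S)-6-bromo-5,8-dimethoxy-2-methylchroman-2-yl]-2-methylpentan-2-ol
Product: 15 1-[(2S)-2-(4-hydroxy-4-methylpentyl)-5,8-dimethoxy-2-methylchroman-6-yl]ethanone, via the dilithiated alkoxide-aryllithium 14 (not isolated)
Conditions: n-BuLi (2.2 equiv), THF, −78 °C; MeC(O)N(OMe)Me, −78 to 0 °C; aq NH4Cl
Reagents that add atoms: N-methoxy-N-methylacetamide, CC(=O)N(C)OC
Why: The first equivalent of n-BuLi deprotonates the tertiary alcohol, the second performs bromine–lithium exchange, and the aryllithium is acylated once by the Weinreb amide (Weinreb ketone synthesis), which does not over-add.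

Step 9
Reactants: 15 1-[(2S)-2-(4-hydroxy-4-methylpentyl)-5,8-dimethoxy-2-methylchroman-6-yl]ethanone
Product: 16 1-[(2S)-2-(4-hydroxy-4-methylpentyl)-5,8-dimethoxy-2-methyl-2H-chromen-6-yl]ethanone
Conditions: DDQ (1.5 equiv), 1,4-dioxane, 80 °C, dark
Reagents that add atoms: none
Why: DDQ abstracts hydride from benzylic C4, whose cation is stabilised by the two ortho donors O1 and 5-OMe, and loss of a C3 proton gives the 2H-chromene (the standard chroman-to-chromene dehydrogenation, known also for 6-acetylchromans); C2 bears no hydrogen and takes no part.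

Step 10
Reactants: 16 1-[(2S)-2-(4-hydroxy-4-methylpentyl)-5,8-dimethoxy-2-methyl-2H-chromen-6-yl]ethanone
Product: 18 1-[(2S)-5,8-dihydroxy-2-(4-hydroxy-4-methylpentyl)-2-methyl-2H-chromen-6-yl]ethanone, via the acetylquinone 17 (not isolated)
Conditions: (NH4)2Ce(NO3)6 (2.5 equiv), MeCN–H2O, 0 °C, 15 min; EtOAc extract shaken with aq Na2S2O4, rt, Ar
Reagents that add atoms: water, O
Why: Two one-electron oxidations of the para-dimethoxyarene by tetravalent cerium, with attack of water at C5 and C8, expel both methoxy groups as methanol (oxidative demethylation, feasible because three oxygen donors on ring A outweigh the acetyl group), and the electrophilic quinone 17 is reduced at once by dithionite, which avoids Lewis-acidic ether cleavage that the tertiary alcohol and the chromene would not survive.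

Step 11
Reactants: 18 1-[(2S)-5,8-dihydroxy-2-(4-hydroxy-4-methylpentyl)-2-methyl-2H-chromen-6-yl]ethanone
Product: 19 1-[(2S)-5-hydroxy-2-(4-hydroxy-4-methylpentyl)-8-(methoxymethoxy)-2-methyl-2H-chromen-6-yl]ethanone
Conditions: MOMCl (1.1 equiv), K2CO3, acetone, rt, Ar, dark
Reagents that add atoms: chloromethyl methyl ether (MOMCl), COCCl
Why: The 5-OH is locked in a hydrogen bond to the acetyl carbonyl and the tertiary alcohol is not deprotonated by K2CO3, so the Williamson-type O-alkylation takes place only at the free 8-phenoxide.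

Step 12
Reactants: 20 4-hydroxybenzaldehyde
Product: 21 4-(methoxymethoxy)benzaldehyde
Conditions: MOMCl, K2CO3, acetone, rt
Reagents that add atoms: chloromethyl methyl ether (MOMCl), COCCl
Why: Williamson-type O-alkylation masks the phenol, whose phenoxide would otherwise deactivate the aldehyde towards enolate addition in step 13.

Step 13
Reactants: 19 1-[(2S)-5-hydroxy-2-(4-hydroxy-4-methylpentyl)-8-(methoxymethoxy)-2-methyl-2H-chromen-6-yl]ethanone; 21 4-(methoxymethoxy)benzaldehyde
Product: 22 (E)-1-[(2S)-5-hydroxy-2-(4-hydroxy-4-methylpentyl)-8-(methoxymethoxy)-2-methyl-2H-chromen-6-yl]-3-[4-(methoxymethoxy)phenyl]prop-2-en-1-one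
Conditions: KOH (50 % aq), EtOH, rt, Ar, dark; then 1 M HCl to pH 5, 0 °C
Reagents that add atoms: none
Why: Claisen–Schmidt condensation of the methyl ketone enolate with a non-enolisable aldehyde, followed by E1cB dehydration, gives the more stable E-enone, the chelated 5-phenoxide being tolerated as in ordinary 2'-hydroxychalcone syntheses and the masked 8-OH removing the air-sensitive hydroquinone dianion.

Step 14
Reactants: 22 (E)-1-[(2S)-5-hydroxy-2-(4-hydroxy-4-methylpentyl)-8-(methoxymethoxy)-2-methyl-2H-chromen-6-yl]-3-[4-(methoxymethoxy)phenyl]prop-2-en-1-one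
Product: 23 (E)-1-[(2S)-5,8-dihydroxy-2-(4-hydroxy-4-methylpentyl)-2-methyl-2H-chromen-6-yl]-3-(4-hydroxyphenyl)prop-2-en-1-one (target)
Conditions: HCl (ca. 1 M in MeOH), rt, Ar, dark
Reagents that add atoms: none
Why: Acid-catalysed transacetalisation removes both aryl MOM groups at room temperature, a deprotection established on pyranochalcones, while ionisation of the aliphatic tertiary alcohol, protonation of the chromene and chalcone-to-flavanone cyclisation are much slower under these conditions.

**Compound list**

1 | 2,5-dimethoxyphenol | COc1ccc(OC)c(O)c1 | starting material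
2 | 1,4-dimethoxy-2-(methoxymethoxy)benzene | COCOc1cc(OC)ccc1OC | intermediate
3 | 4-bromo-2-methylbut-1-ene | C=C(C)CCBr | starting material
4 | [3,6-dimethoxy-2-(methoxymethoxy)phenyl]lithium (not isolated) | [Li]c1c(OC)ccc(OC)c1OCOC | intermediate
5 | [3,6-dimethoxy-2-(methoxymethoxy)phenyl]magnesium bromide (not isolated) | Br[Mg]c1c(OC)ccc(OC)c1OCOC | intermediate
6 | 1,4-dimethoxy-2-(methoxymethoxy)-3-(3-methylbut-3-en-1-yl)benzene | C=C(C)CCc1c(OC)ccc(OC)c1OCOC | intermediate
7 | 3,6-dimethoxy-2-(3-methylbut-3-en-1-yl)phenol | C=C(C)CCc1c(OC)ccc(OC)c1O | intermediate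
8 | methyl vinyl ketone | C=CC(C)=O | starting material
9 | {[(2R)-5,8-dimethoxy-2-methylchroman-2-yl]methyl}palladium trifluoroacetate, RCH2Pd(O2CCF3)(ligand), ligand left out of the SMILES (not isolated) | FC(F)(F)C(=O)O[Pd]C[C@@]1(C)CCc2c(OC)ccc(OC)c2O1 | intermediate
10 | (E)-5-[(2R)-5,8-dimethoxy-2-methylchroman-2-yl]pent-3-en-2-one | CC(=O)/C=C/C[C@@]1(C)CCc2c(OC)ccc(OC)c2O1 | intermediate
11 | 5-[(2S)-5,8-dimethoxy-2-methylchroman-2-yl]pentan-2-one | CC(=O)CCC[C@@]1(C)CCc2c(OC)ccc(OC)c2O1 | intermediate
12 | 5-[(2S)-5,8-dimethoxy-2-methylchroman-2-yl]-2-methylpentan-2-ol | CC(C)(O)CCC[C@@]1(C)CCc2c(OC)ccc(OC)c2O1 | intermediate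
13 | 5-[(2S)-6-bromo-5,8-dimethoxy-2-methylchroman-2-yl]-2-methylpentan-2-ol | CC(C)(O)CCC[C@@]1(C)CCc2c(OC)c(Br)cc(OC)c2O1 | intermediate
14 | lithium alkoxide of 12 lithiated at C6 (not isolated) | [Li]OC(C)(C)CCC[C@@]1(C)CCc2c(OC)c([Li])cc(OC)c2O1 | intermediate
15 | 1-[(2S)-2-(4-hydroxy-4-methylpentyl)-5,8-dimethoxy-2-methylchroman-6-yl]ethanone | CC(C)(O)CCC[C@@]1(C)CCc2c(OC)c(C(C)=O)cc(OC)c2O1 | intermediate
16 | 1-[(2S)-2-(4-hydroxy-4-methylpentyl)-5,8-dimethoxy-2-methyl-2H-chromen-6-yl]ethanone | CC(C)(O)CCC[C@@]1(C)C=Cc2c(OC)c(C(C)=O)cc(OC)c2O1 | intermediate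
17 | (2S)-6-acetyl-2-(4-hydroxy-4-methylpentyl)-2-methyl-2H-chromene-5,8-dione (not isolated) | CC(C)(O)CCC[C@@]1(C)C=CC2=C(O1)C(=O)C=C(C(C)=O)C2=O | intermediate
18 | 1-[(2S)-5,8-dihydroxy-2-(4-hydroxy-4-methylpentyl)-2-methyl-2H-chromen-6-yl]ethanone | CC(C)(O)CCC[C@@]1(C)C=Cc2c(O)c(C(C)=O)cc(O)c2O1 | intermediate
19 | 1-[(2S)-5-hydroxy-2-(4-hydroxy-4-methylpentyl)-8-(methoxymethoxy)-2-methyl-2H-chromen-6-yl]ethanone | CC(C)(O)CCC[C@@]1(C)C=Cc2c(O)c(C(C)=O)cc(OCOC)c2O1 | intermediate
20 | 4-hydroxybenzaldehyde | O=Cc1ccc(O)cc1 | starting material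
21 | 4-(methoxymethoxy)benzaldehyde | COCOc1ccc(C=O)cc1 | intermediate
22 | (E)-1-[(2S)-5-hydroxy-2-(4-hydroxy-4-methylpentyl)-8-(methoxymethoxy)-2-methyl-2H-chromen-6-yl]-3-[4-(methoxymethoxy)phenyl]prop-2-en-1-one | CC(C)(O)CCC[C@@]1(C)C=Cc2c(O)c(C(=O)/C=C/c3ccc(OCOC)cc3)cc(OCOC)c2O1 | intermediate
23 | (E)-1-[(2S)-5,8-dihydroxy-2-(4-hydroxy-4-methylpentyl)-2-methyl-2H-chromen-6-yl]-3-(4-hydroxyphenyl)prop-2-en-1-one | CC(C)(O)CCC[C@@]1(C)C=Cc2c(O)c(C(=O)/C=C/c3ccc(O)cc3)cc(O)c2O1 | target

**Step count**

Total step count: 14.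
Longest linear sequence: 13 (steps 1–11, 13, 14; step 12 is a one-step branch).

**Steps most likely to fail**

Step 4.
- What may go wrong: the phenol O–H of 7 is hydrogen-bonded to the neighbouring methoxy group, so oxypalladation may be slow. Over the long reaction time the vinyl ketone may polymerise and palladium metal may deposit. The alkylpalladium would then be captured incompletely and turnover would stall.
- Fallback (sets out from 7, comes back at 10): the alkylpalladium is trapped by CO, a smaller and faster acceptor, and the enone is attached afterwards by olefination.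
- Compound 7 is treated with Pd(O2CCF3)2, the same ligand, p-benzoquinone and CO (1 atm) in MeOH at rt (enantioselective domino Wacker–carbonylation–methoxylation). This should give methyl 2-[(2R)-5,8-dimethoxy-2-methylchroman-2-yl]acetate F1.
- i-Bu2AlH in toluene at −78 °C reduces the ester to 2-[(2R)-5,8-dimethoxy-2-methylchroman-2-yl]acetaldehyde F2.
- Wittig olefination with the stabilised ylide Ph3P=CHC(O)CH3 in CH2Cl2 gives the E-enone 10.

Step 10.
- What may go wrong: tetravalent cerium may attack the C3=C4 alkene of the chromene. Water or nitrate may also add to the very electrophilic acetylquinone before it is reduced.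
- Fallback (sets out from 12, comes back at 23): the oxidative demethylation is moved to the stage at which ring A carries neither alkene nor acyl group, and the hydroquinone is carried on as its bis-MOM ether.
- Compound 12 is oxidised with (NH4)2Ce(NO3)6 in MeCN–H2O to (2S)-2-(4-hydroxy-4-methylpentyl)-2-methylchroman-5,8-dione F3.
- Na2S2O4 reduces the quinone to (2S)-2-(4-hydroxy-4-methylpentyl)-2-methylchroman-5,8-diol F4.
- The diol is protected at once (MOMCl, K2CO3, acetone, Ar) as 5-[(2S)-5,8-bis(methoxymethoxy)-2-methylchroman-2-yl]-2-methylpentan-2-ol F5.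
- NBS as in step 7 gives 5-[(2S)-6-bromo-5,8-bis(methoxymethoxy)-2-methylchroman-2-yl]-2-methylpentan-2-ol F6.
- Bromine–lithium exchange and Weinreb acylation as in step 8 give 1-[(2S)-2-(4-hydroxy-4-methylpentyl)-5,8-bis(methoxymethoxy)-2-methylchroman-6-yl]ethanone F7.
- DDQ as in step 9 gives 1-[(2S)-2-(4-hydroxy-4-methylpentyl)-5,8-bis(methoxymethoxy)-2-methyl-2H-chromen-6-yl]ethanone F8.
- Claisen–Schmidt condensation with 21 gives (E)-1-[(2S)-2-(4-hydroxy-4-methylpentyl)-5,8-bis(methoxymethoxy)-2-methyl-2H-chromen-6-yl]-3-[4-(methoxymethoxy)phenyl]prop-2-en-1-one F9.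
- HCl in MeOH as in step 14 removes all three MOM groups to give 23.

Step 9.
- What may go wrong: hydride abstraction from the acetyl-deactivated ring may be sluggish and call for prolonged heating. On heating the chromene can open reversibly by a 6π electrocyclic process to an achiral ortho-quinone methide, which erodes the configuration at C2.
- Fallback (sets out from 15, comes back at 16): the alkene is introduced by substitution and elimination, so that the chromene itself never sees heat.
- Wohl–Ziegler bromination of 15 (NBS, AIBN, PhCF3, 80 °C) at benzylic C4 gives 1-[(2S,4RS)-4-bromo-2-(4-hydroxy-4-methylpentyl)-5,8-dimethoxy-2-methylchroman-6-yl]ethanone F10.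
- E2 elimination with DBU in THF at rt gives 16.

**Further compounds**

F1 | step 4 | methyl 2-[(2R)-5,8-dimethoxy-2-methylchroman-2-yl]acetate | COC(=O)C[C@@]1(C)CCc2c(OC)ccc(OC)c2O1
F2 | step 4 | 2-[(2R)-5,8-dimethoxy-2-methylchroman-2-yl]acetaldehyde | O=CC[C@@]1(C)CCc2c(OC)ccc(OC)c2O1
F3 | step 10 | (2S)-2-(4-hydroxy-4-methylpentyl)-2-methylchroman-5,8-dione | CC(C)(O)CCC[C@@]1(C)CCC2=C(O1)C(=O)C=CC2=O
F4 | step 10 | (2S)-2-(4-hydroxy-4-methylpentyl)-2-methylchroman-5,8-diol | CC(C)(O)CCC[C@@]1(C)CCc2c(O)ccc(O)c2O1
F5 | step 10 | 5-[(2S)-5,8-bis(methoxymethoxy)-2-methylchroman-2-yl]-2-methylpentan-2-ol | CC(C)(O)CCC[C@@]1(C)CCc2c(OCOC)ccc(OCOC)c2O1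
F6 | step 10 | 5-[(2S)-6-bromo-5,8-bis(methoxymethoxy)-2-methylchroman-2-yl]-2-methylpentan-2-ol | CC(C)(O)CCC[C@@]1(C)CCc2c(OCOC)c(Br)cc(OCOC)c2O1
F7 | step 10 | 1-[(2S)-2-(4-hydroxy-4-methylpentyl)-5,8-bis(methoxymethoxy)-2-methylchroman-6-yl]ethanone | CC(C)(O)CCC[C@@]1(C)CCc2c(OCOC)c(C(C)=O)cc(OCOC)c2O1
F8 | step 10 | 1-[(2S)-2-(4-hydroxy-4-methylpentyl)-5,8-bis(methoxymethoxy)-2-methyl-2H-chromen-6-yl]ethanone | CC(C)(O)CCC[C@@]1(C)C=Cc2c(OCOC)c(C(C)=O)cc(OCOC)c2O1
F9 | step 10 | (E)-1-[(2S)-2-(4-hydroxy-4-methylpentyl)-5,8-bis(methoxymethoxy)-2-methyl-2H-chromen-6-yl]-3-[4-(methoxymethoxy)phenyl]prop-2-en-1-one | CC(C)(O)CCC[C@@]1(C)C=Cc2c(OCOC)c(C(=O)/C=C/c3ccc(OCOC)cc3)cc(OCOC)c2O1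
F10 | step 9 | 1-[(2S,4RS)-4-bromo-2-(4-hydroxy-4-methylpentyl)-5,8-dimethoxy-2-methylchroman-6-yl]ethanone | CC(C)(O)CCC[C@@]1(C)CC(Br)c2c(OC)c(C(C)=O)cc(OC)c2O1
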